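Numbering: ring A = C1–C5 + C10 (C4 is the gem-dimethyl carbon, C5 the CH bearing the C6–C8 oxobutyl chain, C10 quaternary). C9 is the ring-bound ketone, C11–C15 the chain to the ester carbonyl, and C13 its methyl-bearing CH.
Cuts, in retrosynthetic order: the glycerol O–C15 ester and the O-2 acetate; C9–C11 (aldehyde + Grignard reagent); one C4–CH3 bond (enolate methylation helped by a temporary C3 oxygen); finally C1–C10 and C4–C5 together, which opens ring A.
Enabling feature: the adjacent ring A atoms C5 and C10 hold the C6 chain and the C9 acyl carbon trans, with a methyl on C10. This is the pattern an (E)-2-methyl-2-enal leaves in a [4+2] adduct, and C1–C4 form a plain four-carbon unit that a 3-silyloxypentadiene can supply.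
Forward: enal 5 and diene 7 close ring A (the only ring), and the C11–C15 chain is joined at C9. C4 is then quaternised and C3 deoxygenated, C8, C9 and C15 reach their final oxidation levels in one step, and the glycerol unit is esterified, acetylated and unmasked.
Stereochemistry: C5/C10 relative from the enal geometry and absolute from the (S)-prolinol-derived oxazaborolidinium catalyst; C13 from methyl hydrogen (R)-3-methylglutarate; glycerol C2 from (R)-3-(benzyloxy)propane-1,2-diol.

Key step: step 5

Assumption: the (S)-catalyst is taken to leave the C10-Re/C5-Si face of 5 open, as the formyl C–H···O binding model predicts for 2-methyl enals (the antipodal prolinol is equally available); C4 (until step 13) and C9 (until step 16) are carried as epimer mixtures because both centres are erased.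

Step 1
Reactants: 1 5-hexen-2-one
Product: 2 2-(but-3-en-1-yl)-2-methyl-1,3-dioxolane
Conditions: HOCH2CH2OH, p-TsOH·H2O (cat.), toluene, reflux, Dean–Stark
Reagents that add atoms: ethylene glycol, OCCO
Why: Acid-catalysed ketalisation with azeotropic water removal masks the future C8 ketone against the later Grignard, enolate and hydrazine steps, and the isolated alkene is inert.

Step 2
Reactants: 2 2-(but-3-en-1-yl)-2-methyl-1,3-dioxolane
Product: 4 3-(2-methyl-1,3-dioxolan-2-yl)propanal, via secondary ozonide 3 (not isolated)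
Conditions: O3, CH2Cl2, −78 °C; then PPh3, −78 °C → rt
Reagents that add atoms: ozone, [O-][O+]=O
Why: Ozonolysis with reductive work-up cleaves the terminal alkene to the aldehyde under neutral conditions that leave the dioxolane intact.

Step 3
Reactants: 4 3-(2-methyl-1,3-dioxolan-2-yl)propanal
Product: 5 (E)-2-methyl-5-(2-methyl-1,3-dioxolan-2-yl)pent-2-enal
Conditions: Ph3P=C(CH3)CHO (1.05 equiv), toluene, 80 °C
Reagents that add atoms: 2-(triphenylphosphoranylidene)propanal, CC(C=O)=P(c1ccccc1)(c1ccccc1)c1ccccc1
Why: Wittig olefination with a formyl-stabilised ylide should give the (E)-trisubstituted enal, and a near-stoichiometric amount of ylide prevents a second olefination.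

Step 4
Reactants: 6 ethyl vinyl ketone (pent-1-en-3-one)
Product: 7 (Z)-3-(triisopropylsilyloxy)penta-1,3-diene
Conditions: TIPSOTf, Et3N, CH2Cl2, 0 °C → rt
Reagents that add atoms: triisopropylsilyl triflate, CC(C)[Si](C(C)C)(C(C)C)OS(=O)(=O)C(F)(F)F
Why: Soft enolisation and O-silylation of the enone removes a proton from the ethyl CH2 and should give the (Z)-silyl enol ether, whose terminal methyl is trans to the vinyl group so that the s-cis diene stays accessible.

Step 5
Reactants: 5 (E)-2-methyl-5-(2-methyl-1,3-dioxolan-2-yl)pent-2-enal; 7 (Z)-3-(triisopropylsilyloxy)penta-1,3-diene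
Product: 8 (1R,6R)-1,5-dimethyl-6-[2-(2-methyl-1,3-dioxolan-2-yl)ethyl]-4-(triisopropylsilyloxy)cyclohex-3-ene-1-carbaldehyde (ring A aldehyde, 5R,10R, C4 epimers)
Conditions: (S)-3,3-diphenyl-1-(2-methylphenyl)tetrahydro-1H,3H-pyrrolo[1,2-c][1,3,2]oxazaborole (24 mol %), HNTf2 (20 mol %), CH2Cl2, −78 → −40 °C; Et3N quench
Reagents that add atoms: none
Why: The formyl oxygen of 5 binds to the boron of the N-protonated oxazaborolidine, a formyl C–H···O contact holds the s-trans enal over one of the geminal phenyl groups, and 7 adds to the open face in a concerted, asynchronous, suprafacial [4+2] cycloaddition in which C4–C5 bonding runs ahead of C1–C10. The closest known reaction type is the oxazaborolidinium-catalysed Diels–Alder reaction of 2-silyloxy dienes with 2-methyl and 2,3-disubstituted enals. Ring A closes intermolecularly by two new σ bonds, four ring atoms (C1–C4) coming from the diene and two (C5, C10) from the enal alkene. The C5/C10 relative configuration follows from retention of the (E)-geometry, which leaves the C6 chain and the C9 formyl group trans; the absolute configuration follows from the (S)-catalyst, which should leave only the C10-Re/C5-Si face accessible; and the C4 methine (endo/exo outcome) needs no control because step 13 makes it quaternary. The required regioselectivity is secured by the C3 silyloxy group, which makes C4 the nucleophilic diene terminus and pairs it with the electrophilic β-carbon C5, and by the (Z)-enol ether geometry, which keeps the C4 methyl outside the s-cis diene. Ketal and silyl enol ether should survive because the oxazaborolidine is kept in slight excess over HNTf2, the temperature stays low and the mixture is quenched with Et3N before warming.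

Step 6
Reactants: 9 methyl hydrogen (R)-3-methylglutarate [(R)-5-methoxy-3-methyl-5-oxopentanoic acid]
Product: 10 methyl (R)-5-hydroxy-3-methylpentanoate
Conditions: BH3·SMe2, THF, 0 °C → rt; MeOH quench
Reagents that add atoms: none
Why: Chemoselective borane reduction of a carboxylic acid beside a methyl ester turns the acid terminus into the future C11 carbinol and does not touch the C13 stereocentre.

Step 7
Reactants: 10 methyl (R)-5-hydroxy-3-methylpentanoate
Product: 11 methyl (S)-5-bromo-3-methylpentanoate
Conditions: CBr4, PPh3, CH2Cl2, 0 °C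
Reagents that add atoms: carbon tetrabromide, BrC(Br)(Br)Br
Why: The Appel reaction replaces the primary hydroxyl under neutral conditions before the δ-hydroxy ester can lactonise (the descriptor changes by CIP ranking only).

Step 8
Reactants: 11 methyl (S)-5-bromo-3-methylpentanoate
Product: 12 (S)-5-bromo-3-methylpentan-1-ol
Conditions: iBu2AlH (2.2 equiv), CH2Cl2, −78 → 0 °C; aq. potassium sodium tartrate
Reagents that add atoms: none
Why: Hydride reduction of the ester with iBu2AlH gives the primary alcohol (future C15), and a primary alkyl bromide is not attacked at this temperature.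

Step 9
Reactants: 12 (S)-5-bromo-3-methylpentan-1-ol
Product: 13 (S)-{[(5-bromo-3-methylpentyl)oxy]methyl}benzene
Conditions: BnOC(=NH)CCl3, TfOH (cat.), CH2Cl2–cyclohexane, 0 °C → rt
Reagents that add atoms: benzyl 2,2,2-trichloroacetimidate, ClC(Cl)(Cl)C(=N)OCc1ccccc1
Why: Acid-catalysed O-benzylation with the trichloroacetimidate avoids an alkoxide, which would displace bromide and close a tetrahydropyran.

Step 10
Reactants: 13 (S)-{[(5-bromo-3-methylpentyl)oxy]methyl}benzene; 8 ring A aldehyde
Product: 15 (4R)-6-(benzyloxy)-1-{(1R,6R)-1,5-dimethyl-6-[2-(2-methyl-1,3-dioxolan-2-yl)ethyl]-4-(triisopropylsilyloxy)cyclohex-3-en-1-yl}-4-methylhexan-1-ol (C9 carbinol, C4 and C9 epimers), via Grignard reagent 14 (not isolated)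
Conditions: 13, Mg, THF, 40 °C; then 8, THF, −78 → 0 °C; sat. aq NH4Cl
Reagents that add atoms: none
Why: Grignard addition to the non-enolisable neopentyl aldehyde forms C9–C11; ketal, silyl enol ether and benzyl ether are inert, and the new C9 centre needs no control because step 16 oxidises it.

Step 11
Reactants: 15 C9 carbinol
Product: 16 bis(benzyl ether), the C9-O-benzyl derivative of 15 (5R,10R,13R, C4 and C9 epimers)
Conditions: NaH, BnBr, Bu4NI (cat.), DMF, 0 °C → rt
Reagents that add atoms: benzyl bromide, BrCc1ccccc1
Why: Williamson etherification caps the C9 hydroxyl before the enone exists, because a free alkoxide on the carbon attached to the γ-position of an enone could fragment by a vinylogous retro-aldol path and would also compete for MeI in step 13.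

Step 12
Reactants: 16 bis(benzyl ether)
Product: 17 (4R,5R)-4-[(4R)-1,6-bis(benzyloxy)-4-methylhexyl]-4,6-dimethyl-5-[2-(2-methyl-1,3-dioxolan-2-yl)ethyl]cyclohex-2-en-1-one (C1=C2–C3=O enone, C4 and C9 epimers)
Conditions: Pd(OAc)2 (1.2 equiv), DMSO, 45 °C
Reagents that add atoms: none
Why: In the Saegusa–Ito oxidation divalent palladium replaces silicon at C2 and syn β-hydride loss from C1 gives the C1=C2 enone regiospecifically, releasing zerovalent palladium.

Step 13
Reactants: 17 C1=C2–C3=O enone
Product: 19 (4R,5S)-4-[(4R)-1,6-bis(benzyloxy)-4-methylhexyl]-4,6,6-trimethyl-5-[2-(2-methyl-1,3-dioxolan-2-yl)ethyl]cyclohex-2-en-1-one (gem-dimethyl enone; C5 reads S only through CIP ranking, no bond at C5 changes), via lithium dienolate 18 (not isolated)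
Conditions: LiN(iPr)2 (1.3 equiv), THF, −78 °C; MeI, DMPU, −78 → 0 °C
Reagents that add atoms: iodomethane, CI
Why: In this kinetic α′-enolate alkylation C10 is quaternary, so C4–H is the only enolisable position of the enone, and C-methylation completes the gem-dimethyl group and erases the C4 stereocentre.

Step 14
Reactants: 19 gem-dimethyl enone
Product: 20 (3S,4R)-4-[(4R)-1,6-dihydroxy-4-methylhexyl]-2,2,4-trimethyl-3-[2-(2-methyl-1,3-dioxolan-2-yl)ethyl]cyclohexan-1-one (keto diol, C9 epimers)
Conditions: H2 (1 atm), Pd(OH)2/C, EtOAc–EtOH, rt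
Reagents that add atoms: none
Why: Heterogeneous catalytic hydrogenation saturates C1=C2 and hydrogenolyses both benzyl ethers in one operation, while the hindered C3 ketone and the ketal are not reduced.

Step 15
Reactants: 20 keto diol
Product: 22 (4R)-4-methyl-1-{(1R,2R)-1,3,3-trimethyl-2-[2-(2-methyl-1,3-dioxolan-2-yl)ethyl]cyclohexyl}hexane-1,6-diol (C9 epimers), via C3 hydrazone 21 (not isolated)
Conditions: N2H4·H2O, KOH, diethylene glycol, 130 °C, then 200 °C
Reagents that add atoms: none
Why: Wolff–Kishner reduction is the classical deoxygenation of ring ketones flanked by a gem-dimethyl carbon, it tolerates free alcohols and the base-stable dioxolane, and no stereocentre is α to the carbonyl.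

Step 16
Reactants: 22 diol ketal
Product: 23 (3R)-3-methyl-6-oxo-6-[(1R,2R)-1,3,3-trimethyl-2-(3-oxobutyl)cyclohexyl]hexanoic acid
Conditions: CrO3, H2SO4, H2O, acetone, 0 °C → rt; iPrOH quench
Reagents that add atoms: water, O
Why: Jones oxidation takes the C9 carbinol to the ketone and the C15 alcohol through the aldehyde hydrate to the acid, and the aqueous sulfuric acid in acetone exchanges the dioxolane at the same time, freeing the C8 ketone.

Step 17
Reactants: 23 diketo acid; 24 (R)-3-(benzyloxy)propane-1,2-diol (3-O-benzyl-sn-glycerol)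
Product: 25 (2S)-3-(benzyloxy)-2-hydroxypropyl (3R)-3-methyl-6-oxo-6-[(1R,2R)-1,3,3-trimethyl-2-(3-oxobutyl)cyclohexyl]hexanoate
Conditions: 24 (1.5 equiv), DCC, 4-(dimethylamino)pyridine (DMAP, cat.), CH2Cl2, 0 °C
Reagents that add atoms: none
Why: Steglich esterification at low temperature with the diol in excess acylates the primary hydroxyl in preference to the secondary one, as is usual for 1-acyl-3-O-benzyl-sn-glycerols, and does not touch glycerol C2.

Step 18
Reactants: 25 monoester
Product: 26 (2S)-2-acetoxy-3-(benzyloxy)propyl (3R)-3-methyl-6-oxo-6-[(1R,2R)-1,3,3-trimethyl-2-(3-oxobutyl)cyclohexyl]hexanoate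
Conditions: Ac2O, pyridine, DMAP (cat.), CH2Cl2, 0 °C
Reagents that add atoms: acetic anhydride, CC(=O)OC(C)=O
Why: DMAP-catalysed acetylation of the remaining secondary hydroxyl, run directly after step 17, fixes the 1,2-diacyl pattern before the long-chain acyl group can migrate.

Step 19
Reactants: 26 benzyl-protected diacylglycerol
Product: 27 (2S)-2-acetoxy-3-hydroxypropyl (3R)-3-methyl-6-oxo-6-[(1R,2R)-1,3,3-trimethyl-2-(3-oxobutyl)cyclohexyl]hexanoate (CNP0287223.1)
Conditions: H2 (1 atm), 10% Pd/C, EtOAc, rt; rapid chromatography on boric acid-treated silica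
Reagents that add atoms: none
Why: Benzyl ether hydrogenolysis is neutral, the molecule has no C=C bond and its ketones and esters are inert, so the primary hydroxyl should be freed without acetyl migration from O-2 to O-3.

Compound list
1 | 5-hexen-2-one | CC(=O)CCC=C | starting material
2 | 2-(but-3-en-1-yl)-2-methyl-1,3-dioxolane | CC1(CCC=C)OCCO1 | intermediate
3 | 3-[2-(2-methyl-1,3-dioxolan-2-yl)ethyl]-1,2,4-trioxolane (secondary ozonide, not isolated) | CC1(CCC2OCOO2)OCCO1 | intermediate
4 | 3-(2-methyl-1,3-dioxolan-2-yl)propanal | CC1(CCC=O)OCCO1 | intermediate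
5 | (E)-2-methyl-5-(2-methyl-1,3-dioxolan-2-yl)pent-2-enal | O=C/C(C)=C/CCC1(C)OCCO1 | intermediate
6 | ethyl vinyl ketone | CCC(=O)C=C | starting material
7 | (Z)-3-(triisopropylsilyloxy)penta-1,3-diene | C=C/C(O[Si](C(C)C)(C(C)C)C(C)C)=C/C | intermediate
8 | ring A aldehyde (5R,10R, C4 epimers) | CC1(CC[C@@H]2C(C)C(O[Si](C(C)C)(C(C)C)C(C)C)=CC[C@@]2(C)C=O)OCCO1 | intermediate
9 | methyl hydrogen (R)-3-methylglutarate | OC(=O)C[C@@H](C)CC(=O)OC | starting material
10 | methyl (R)-5-hydroxy-3-methylpentanoate | OCC[C@@H](C)CC(=O)OC | intermediate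
11 | methyl (S)-5-bromo-3-methylpentanoate | BrCC[C@@H](C)CC(=O)OC | intermediate
12 | (S)-5-bromo-3-methylpentan-1-ol | BrCC[C@@H](C)CCO | intermediate
13 | (S)-{[(5-bromo-3-methylpentyl)oxy]methyl}benzene | BrCC[C@@H](C)CCOCc1ccccc1 | intermediate
14 | [(S)-5-(benzyloxy)-3-methylpentyl]magnesium bromide (not isolated) | Br[Mg]CC[C@@H](C)CCOCc1ccccc1 | intermediate
15 | C9 carbinol (C4 and C9 epimers) | CC1(CC[C@@H]2C(C)C(O[Si](C(C)C)(C(C)C)C(C)C)=CC[C@@]2(C)C(O)CC[C@@H](C)CCOCc3ccccc3)OCCO1 | intermediate
16 | C9,C15-bis(benzyl ether) silyl enol ether | CC1(CC[C@@H]2C(C)C(O[Si](C(C)C)(C(C)C)C(C)C)=CC[C@@]2(C)C(OCc3ccccc3)CC[C@@H](C)CCOCc3ccccc3)OCCO1 | intermediate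
17 | C1=C2–C3=O enone (C4 and C9 epimers) | CC1(CC[C@@H]2C(C)C(=O)C=C[C@@]2(C)C(OCc3ccccc3)CC[C@@H](C)CCOCc3ccccc3)OCCO1 | intermediate
18 | lithium C3–C4 dienolate of 17 (not isolated) | CC1(CC[C@@H]2C(C)=C([O-])C=C[C@@]2(C)C(OCc3ccccc3)CC[C@@H](C)CCOCc3ccccc3)OCCO1.[Li+] | intermediate
19 | gem-dimethyl enone | CC1(CC[C@@H]2C(C)(C)C(=O)C=C[C@@]2(C)C(OCc3ccccc3)CC[C@@H](C)CCOCc3ccccc3)OCCO1 | intermediate
20 | keto diol | CC1(CC[C@@H]2C(C)(C)C(=O)CC[C@@]2(C)C(O)CC[C@@H](C)CCO)OCCO1 | intermediate
21 | C3 hydrazone of 20 (not isolated) | CC1(CC[C@@H]2C(C)(C)C(=NN)CC[C@@]2(C)C(O)CC[C@@H](C)CCO)OCCO1 | intermediate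
22 | diol ketal | CC1(CC[C@@H]2C(C)(C)CCC[C@@]2(C)C(O)CC[C@@H](C)CCO)OCCO1 | intermediate
23 | diketo acid | CC(=O)CC[C@@H]1C(C)(C)CCC[C@@]1(C)C(=O)CC[C@@H](C)CC(=O)O | intermediate
24 | (R)-3-(benzyloxy)propane-1,2-diol | OC[C@H](COCc1ccccc1)O | starting material
25 | 1-acyl-3-O-benzyl-sn-glycerol | CC(=O)CC[C@@H]1C(C)(C)CCC[C@@]1(C)C(=O)CC[C@@H](C)CC(=O)OC[C@H](COCc2ccccc2)O | intermediate
26 | 1-acyl-2-acetyl-3-O-benzyl-sn-glycerol | CC(=O)CC[C@@H]1C(C)(C)CCC[C@@]1(C)C(=O)CC[C@@H](C)CC(=O)OC[C@H](COCc2ccccc2)OC(C)=O | intermediate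
27 | CNP0287223.1 | CC(=O)CC[C@@H]1C(C)(C)CCC[C@@]1(C)C(=O)CC[C@@H](C)CC(=O)OC[C@H](CO)OC(C)=O | target

Total step count: 19. Longest linear sequence: 14 steps (1–3, 5, 10–19). The branch 6–9 followed by 10–19 is equally long.

Steps most likely to fail

Step 5. The trisubstituted enal may react sluggishly. Facial selectivity may erode if the temperature has to be raised. The ketal oxygens may also tie up the acid catalyst or ionise, so that diene is consumed by side reactions.
The fallback replaces asymmetric catalysis by a classical resolution, sets out from 5 and 7 and returns at 8. The cycloaddition is promoted by the achiral Lewis acid Me2AlCl (CH2Cl2, −78 °C) to give racemic ring A aldehyde F1. NaBH4 in EtOH reduces it to racemic neopentyl alcohol F2. Steglich esterification with (S)-2-methoxy-2-phenylacetic acid, followed by chromatographic separation of the diastereomers, provides the (5R,10R) O-methylmandelate F3. LiAlH4 releases enantiopure neopentyl alcohol F4, and Dess–Martin periodinane oxidises it to 8.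

Step 15. Hydrazone formation at the hindered C3 carbonyl may stay incomplete, azine formation may compete, and prolonged heating in strong base may degrade material.
The fallback swaps the hydrazone chemistry for a radical deoxygenation, sets out from 19 and returns at 22. NaBH4 with NiCl2·6H2O in MeOH reduces both C1=C2 and C3=O while keeping the benzyl ethers, giving saturated C3 alcohol F5. NaH, CS2 and MeI convert it to S-methyl xanthate F6. Bu3SnH with azobisisobutyronitrile in refluxing toluene (Barton–McCombie deoxygenation) gives deoxygenated bis(benzyl ether) F7. Hydrogenolysis over Pd(OH)2/C then gives 22.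

Step 17. Acylation may also reach the secondary hydroxyl, and the acyl group may migrate from O-1 to O-2 under DMAP, which would lower regiochemical purity.
The fallback creates the secondary hydroxyl instead of differentiating two hydroxyls, sets out from 23 and returns at 25. Acid 23 opens purchased (R)-benzyl glycidyl ether F8 at its unsubstituted carbon (Bu4NBr cat., toluene, 90 °C). This SN2 epoxide opening by the carboxylate leaves the stereocentre untouched and gives 25 directly.

Further compounds
F1 | step 5 | racemic ring A aldehyde (racemate of 8, relative configuration drawn) | CC1(CC[C@@H]2C(C)C(O[Si](C(C)C)(C(C)C)C(C)C)=CC[C@@]2(C)C=O)OCCO1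
F2 | step 5 | racemic neopentyl alcohol (relative configuration drawn) | CC1(CC[C@@H]2C(C)C(O[Si](C(C)C)(C(C)C)C(C)C)=CC[C@@]2(C)CO)OCCO1
F3 | step 5 | (5R,10R) O-methylmandelate, ester of the C9 alcohol with (S)-2-methoxy-2-phenylacetic acid | CC1(CC[C@@H]2C(C)C(O[Si](C(C)C)(C(C)C)C(C)C)=CC[C@@]2(C)COC(=O)[C@@H](OC)c3ccccc3)OCCO1
F4 | step 5 | enantiopure (5R,10R) neopentyl alcohol | CC1(CC[C@@H]2C(C)C(O[Si](C(C)C)(C(C)C)C(C)C)=CC[C@@]2(C)CO)OCCO1
F5 | step 15 | saturated C3 alcohol, bis(benzyl ether) | CC1(CC[C@@H]2C(C)(C)C(O)CC[C@@]2(C)C(OCc3ccccc3)CC[C@@H](C)CCOCc3ccccc3)OCCO1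
F6 | step 15 | C3 S-methyl xanthate | CC1(CC[C@@H]2C(C)(C)C(OC(=S)SC)CC[C@@]2(C)C(OCc3ccccc3)CC[C@@H](C)CCOCc3ccccc3)OCCO1
F7 | step 15 | deoxygenated bis(benzyl ether) | CC1(CC[C@@H]2C(C)(C)CCC[C@@]2(C)C(OCc3ccccc3)CC[C@@H](C)CCOCc3ccccc3)OCCO1
F8 | step 17 | (R)-benzyl glycidyl ether (purchased) | C1[C@H](COCc2ccccc2)O1
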